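The L charged is a fixed sum: what is left, what has become D (one L each, I assume) and what has gone some other way.

| setting | blue | ochre | green | flask |
|---|---|---|---|---|
| Z | 0.20 M | 0.80 M | 0.40 M | 0.40 M |
| L | 0.48 M | 0.48 M | 0.48 M | 0.480 M |
| X | 80 mM | 80 mM | 160 mM | 80 mM |
| remark | run made earlier | run made earlier | run made earlier |  |

| run | time / h | D / % | Z / % |
|---|---|---|---|
| blue | 4.00 | 21.0 | 57.6 |
| blue | 8.00 | 38.5 | 36.8 |
| blue | 12.0 | 50.1 | 22.9 |
| blue | 15.0 | 51.0 | 16.9 |
| blue | 20.0 | 53.3 | 12.0 |
| ochre | 1.50 | 6.6 | 82.9 |
| ochre | 3.00 | 11.4 | 70.8 |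
| ochre | 6.00 | 20.5 | 58.4 |
| ochre | 10.0 | 22.5 | 48.3 |
| ochre | 20.0 | 23.0 | 34.2 |
| green | 4.00 | 35.9 | 38.4 |
| green | 8.00 | 52.7 | 18.3 |
| green | 12.0 | 55.5 | 9.9 |
| green | 15.0 | 56.2 | 8.2 |
| green | 20.0 | 56.7 | 1.9 |

(standard deviation of a reading: 1 percentage point)

- the analysis behind the earlier runs scatters by 1 percentage point, standard deviation
- no earlier run changes the charge of L; that part of a forecast is a guess

1. apparent order in X when 50 % of the Z are converted (percent change of the rate of making D for one percent more X charged)
2. apparent order in L when 50 % of the Z are converted (percent change of the rate of making D for one percent more L charged)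

The blue run looks contradictory. Of 0.48 M of L charged, D stands at 0.107 M after 20.0 h, yet from 15.0 h on Z still loses 4.9 percentage points while D gains 2.3 points. I clear this up by supposing that L also leaves by a path of its own, at a fixed fraction per hour. The D still to come in blue then falls with the L left, which gives the rate λ:

λ = ln[(D at the end − D at 4.00 h) / (D at the end − D at 8.00 h)] / (8.00 h − 4.00 h) = 0.195 h⁻¹

The flask's charge of Z lies between blue and ochre, so I take the mean of their rates of Z loss, k, and from it the time τ to 50 %:

k = 0.107 h⁻¹, τ = ln 2 / k = 6.46 h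

s = λτ = 1.26

This s, the lifetimes of L spent by 50 % conversion, carries the argument. A fixed fraction per hour does not depend on the L charged, so if D is made in proportion to L, my order in L is 1; that is a guess, since no run changes L. Green's k of 0.239 h⁻¹ suggests Z falls in proportion to X. One percent more X then shortens τ by one percent and raises the L left by s percent, so my order in X is 1 + s = 2.26.

The forecast gives 0.9 in X and 0.2 in L, on the ground “That sharp stop looks like L running out, with the rate nearly independent of L until then, so the order in L is small”. Both my orders are higher than its numbers.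

The flask gives 2.0 in X and 1.0 in L.

    X + G ⇌ E (K = 20.0 M⁻¹, k = 13.0 M⁻¹ h⁻¹)
    L + E → X + D (k = 4.00 M⁻¹ h⁻¹)
    L → J (k = 0.170 h⁻¹)
    Z + X → X + G (k = 1.90 M⁻¹ h⁻¹)

The flask reaches 50 % at 6.14 h, which makes s 1.20. The green run, with twice the X, spends s = 0.565, and its D reads 56.7 % at 20.0 h against the flask's 38.9 % at 25.0 h. In the flask, the half-life of L on the path to J, 4.1 h at 25.0 h, is shorter than the 6.14 h that Z takes to reach 50 %. At 25.0 h the flask holds 16 % of its Z against 0.022 % of L, the limiting reagent.

The data come from a simulation for an exercise, noise included.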